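## Retrosynthetic overview

1. Target 19 comes from tigloylation of ketol 17. C7–H and C8–O are introduced last, both from the α face, by copper-hydride reduction and Rubottom oxidation of dienone 14.
2. Dienone 14 comes from trans-decalone 9 by two enone-forming oxidations around an isopropenyl conjugate addition; the C7 configuration is deliberately erased and then reset by hydride.
3. Key step: ring A is closed onto ring B by a stannyl-radical-triggered 6-endo vinyl-radical cyclization of alkynyl carbinol 5. It forms C4–C5 (quaternary C5) and the trans ring fusion; hydrogenation then sets C4.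
4. Carbinol 5 comes from an enantioselective Nozaki–Hiyama–Kishi coupling of iodoenone 2 (made from 3-methylcyclohexenone 1) with pent-4-ynal 3. C1 is the only reagent-controlled stereocentre.
5. Ring order: ring B is bought (compound 1); ring A is formed in the radical step.

Convention: bicyclic compounds carry eremophilane locants. Ring A is C1–C2–C3–C4–C5–C10 and ring B is C5–C6–C7–C8–C9–C10; C14 is the methyl on C5, C15 the methyl on C4, and C11–C13 the isopropenyl group on C7. β is the face of the C5 methyl and α the opposite face.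

Assumption: both antipodes of the valine-derived oxazoline sulfonamide ligand of step 2 are at hand, and the one that gives the (S)-carbinol is chosen after one test run.

## Route

Step 1
Reactants: 1 3-methylcyclohex-2-en-1-one
Product: 2 2-iodo-3-methylcyclohex-2-en-1-one
Conditions: I2, DMAP (cat.), K2CO3, THF/H2O, 25 °C
Reagents that add atoms: iodine, II
Why: Amine-catalysed α-iodination of the enone (addition–iodination–elimination, Baylis–Hillman-type) gives the vinyl iodide for the chromium coupling, and no stereocentre is formed.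

Step 2
Reactants: 2 2-iodo-3-methylcyclohex-2-en-1-one; 3 pent-4-ynal
Product: 5 (S)-2-(1-hydroxypent-4-yn-1-yl)-3-methylcyclohex-2-en-1-one, via trimethylsilyl ether 4 (not isolated)
Conditions: CrCl2 (10 mol %), N-[2-(4-isopropyl-4,5-dihydrooxazol-2-yl)-6-methylphenyl]methanesulfonamide (12 mol %), Et3N (cat.), NiCl2(2,9-dimethyl-1,10-phenanthroline) (2 mol %), Mn, Me3SiCl, MeCN, 25 °C; then 1 M HCl, THF
Reagents that add atoms: none
Why: Catalytic asymmetric Nozaki–Hiyama–Kishi coupling, in which the alkenylchromium species adds only to the aldehyde (ketone and alkyne are inert) and the chiral sulfonamide ligand on chromium sets C1 as S.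

Step 3
Reactants: 5 (S)-2-(1-hydroxypent-4-yn-1-yl)-3-methylcyclohex-2-en-1-one
Product: 7 1α-hydroxy-5β-methyl-4-methylidene-10αH-decalin-9-one (trans-fused), via vinylstannane 6 (not isolated)
Conditions: Bu3SnH (1.3 equiv, slow addition), Et3B (cat.), air, toluene (0.01 M), 0 °C; then HCl (1 M in Et2O), 0 °C
Reagents that add atoms: none
Why: Stork-type hydrostannylative radical cyclization in which Bu3Sn• adds to the alkyne terminus, the C4 vinyl radical closes 6-endo onto the enone β-carbon C5 (attack at the acyl-bearing C10 is polarity-mismatched) from the α face because the O–H···O=C9 hydrogen bond of the (S)-carbinol holds the side chain on that face, the C10 α-keto radical then takes hydrogen from Bu3SnH anti to the new C5 methyl to give the trans fusion, and acid removes the tin.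

Step 4
Reactants: 7 1α-hydroxy-5β-methyl-4-methylidene-10αH-decalin-9-one
Product: 8 1α-hydroxy-4β,5β-dimethyl-10αH-decalin-9-one
Conditions: H2 (1 atm), Pd/C, EtOAc, 25 °C
Reagents that add atoms: none
Why: Heterogeneous hydrogenation of the exocyclic alkene from the α face, anti to the axial C5 methyl on the neighbouring carbon, sets the C4 methyl β (cis to C14).

Step 5
Reactants: 8 1α-hydroxy-4β,5β-dimethyl-10αH-decalin-9-one
Product: 9 1α-acetoxy-4β,5β-dimethyl-10αH-decalin-9-one
Conditions: Ac2O, pyridine, DMAP (cat.), CH2Cl2, 0 °C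
Reagents that add atoms: acetic anhydride, CC(=O)OC(C)=O
Why: DMAP-catalysed acylation of the secondary alcohol, under base too weak to enolize towards the hindered C10–H, so neither elimination nor epimerization occurs.

Step 6
Reactants: 9 1α-acetoxy-4β,5β-dimethyl-10αH-decalin-9-one
Product: 11 1α-acetoxy-4β,5β-dimethyl-10αH-decal-7-en-9-one, via trimethylsilyl enol ether 10 (not isolated)
Conditions: LiN(SiMe3)2, Me3SiCl, THF, −78 °C; then Pd(OAc)2 (10 mol %), O2 (1 atm), DMSO, 25 °C
Reagents that add atoms: none
Why: Kinetic deprotonation at the C8 methylene (C10–H is tertiary and shielded, so the β-acetoxy group is not eliminated) with in situ silylation, followed by Saegusa–Ito oxidation of the silyl enol ether to the C7–C8 enone.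

Step 7
Reactants: 11 1α-acetoxy-4β,5β-dimethyl-10αH-decal-7-en-9-one; 12 prop-1-en-2-ylmagnesium bromide
Product: 14 1α-acetoxy-10αH-eremophila-7,11-dien-9-one, via trimethylsilyl enol ether 13 (not isolated)
Conditions: CuBr·SMe2 (10 mol %), Me3SiCl, THF, −78 °C; then Pd(OAc)2 (10 mol %), O2 (1 atm), DMSO, 25 °C
Reagents that add atoms: none
Why: Copper-catalysed conjugate addition of the isopropenyl Grignard reagent with chlorosilane trapping (the group enters α, anti to C14), followed by a second Saegusa–Ito oxidation that removes the C7 hydrogen and so erases this unwanted C7 configuration.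

Step 8
Reactants: 14 1α-acetoxy-10αH-eremophila-7,11-dien-9-one
Product: 17 1α-acetoxy-8α-hydroxy-7αH,10αH-eremophil-11-en-9-one, via silyl enol ether 15 (not isolated), via silyloxy epoxide 16 (not isolated)
Conditions: [CuH(PPh3)]6 (5 mol %), PhMe2SiH (1.05 equiv), toluene, 25 °C; then dimethyldioxirane, acetone, −78 °C; then AcOH, H2O, THF, 0 °C
Reagents that add atoms: dimethyldioxirane, CC1(C)OO1
Why: Copper-hydride 1,4-hydrosilylation delivers hydride to C7 from the α face (the β face is blocked by the syn-axial C5 methyl), which leaves the isopropenyl group β, and Rubottom oxidation of the resulting silyl enol ether from the α face (anti to the isopropenyl group) followed by hydrolysis gives the 8α-alcohol.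

Step 9
Reactants: 17 1α-acetoxy-8α-hydroxy-7αH,10αH-eremophil-11-en-9-one; 18 (E)-2-methylbut-2-enoyl chloride (tigloyl chloride)
Product: 19 1α-acetoxy-8α-[(E)-2-methylbut-2-enoyloxy]-10αH-eremophil-11-en-9-one, (1S,4S,5R,7R,8R,10S), the target
Conditions: pyridine, DMAP (cat.), CH2Cl2, 0 °C
Reagents that add atoms: none
Why: Acylation of the α-ketol with the acid chloride under weak base leaves C8 and C10 untouched, and the E geometry of the ester comes unchanged from the reagent.

## Compound list

1 | 3-methylcyclohex-2-en-1-one | CC1=CC(=O)CCC1 | starting material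
2 | 2-iodo-3-methylcyclohex-2-en-1-one | CC1=C(I)C(=O)CCC1 | intermediate
3 | pent-4-ynal | C#CCCC=O | starting material
4 | (S)-3-methyl-2-[1-(trimethylsilyloxy)pent-4-yn-1-yl]cyclohex-2-en-1-one | C#CCC[C@H](O[Si](C)(C)C)C1=C(C)CCCC1=O | intermediate (not isolated)
5 | (S)-2-(1-hydroxypent-4-yn-1-yl)-3-methylcyclohex-2-en-1-one | C#CCC[C@H](O)C1=C(C)CCCC1=O | intermediate
6 | 1α-hydroxy-5β-methyl-4-[(tributylstannyl)methylidene]-10αH-decalin-9-one (E/Z mixture) | C1CC(=O)[C@@H]2[C@@H](O)CCC(=C[Sn](CCCC)(CCCC)CCCC)[C@@]2(C)C1 | intermediate (not isolated)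
7 | 1α-hydroxy-5β-methyl-4-methylidene-10αH-decalin-9-one | C1CC(=O)[C@@H]2[C@@H](O)CCC(=C)[C@@]2(C)C1 | intermediate
8 | 1α-hydroxy-4β,5β-dimethyl-10αH-decalin-9-one | C1CC(=O)[C@@H]2[C@@H](O)CC[C@H](C)[C@@]2(C)C1 | intermediate
9 | 1α-acetoxy-4β,5β-dimethyl-10αH-decalin-9-one | C1CC(=O)[C@@H]2[C@@H](OC(C)=O)CC[C@H](C)[C@@]2(C)C1 | intermediate
10 | 1α-acetoxy-4β,5β-dimethyl-9-(trimethylsilyloxy)-10αH-decal-8-ene | C1C=C(O[Si](C)(C)C)[C@@H]2[C@@H](OC(C)=O)CC[C@H](C)[C@@]2(C)C1 | intermediate (not isolated)
11 | 1α-acetoxy-4β,5β-dimethyl-10αH-decal-7-en-9-one | C1=CC(=O)[C@@H]2[C@@H](OC(C)=O)CC[C@H](C)[C@@]2(C)C1 | intermediate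
12 | prop-1-en-2-ylmagnesium bromide | C=C(C)[Mg]Br | starting material
13 | 1α-acetoxy-7α-isopropenyl-4β,5β-dimethyl-9-(trimethylsilyloxy)-10αH-decal-8-ene | C=C(C)[C@H]1C=C(O[Si](C)(C)C)[C@@H]2[C@@H](OC(C)=O)CC[C@H](C)[C@@]2(C)C1 | intermediate (not isolated)
14 | 1α-acetoxy-10αH-eremophila-7,11-dien-9-one | C=C(C)C1=CC(=O)[C@@H]2[C@@H](OC(C)=O)CC[C@H](C)[C@@]2(C)C1 | intermediate
15 | 1α-acetoxy-9-(dimethylphenylsilyloxy)-7αH,10αH-eremophila-8,11-diene | C=C(C)[C@@H]1C=C(O[Si](C)(C)c3ccccc3)[C@@H]2[C@@H](OC(C)=O)CC[C@H](C)[C@@]2(C)C1 | intermediate (not isolated)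
16 | 1α-acetoxy-8α,9α-epoxy-9β-(dimethylphenylsilyloxy)-7αH,10αH-eremophil-11-ene | C=C(C)[C@@H]1[C@H]3O[C@@]3(O[Si](C)(C)c4ccccc4)[C@@H]2[C@@H](OC(C)=O)CC[C@H](C)[C@@]2(C)C1 | intermediate (not isolated)
17 | 1α-acetoxy-8α-hydroxy-7αH,10αH-eremophil-11-en-9-one | C=C(C)[C@@H]1[C@@H](O)C(=O)[C@@H]2[C@@H](OC(C)=O)CC[C@H](C)[C@@]2(C)C1 | intermediate
18 | (E)-2-methylbut-2-enoyl chloride | ClC(=O)/C(C)=C/C | starting material
19 | 1α-acetoxy-8α-[(E)-2-methylbut-2-enoyloxy]-10αH-eremophil-11-en-9-one, (1S,4S,5R,7R,8R,10S) | C=C(C)[C@H]1C[C@@]2(C)[C@H](C(=O)[C@@H]1OC(=O)/C(C)=C/C)[C@@H](OC(C)=O)CC[C@@H]2C | target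

## Step count and risks

Total step count: 9. Longest linear sequence: 9 steps (1 → 19); compounds 3, 12 and 18 are bought.

The three steps most likely to fail:

Step 3 (key cyclization). The vinyl radical must close 6-endo at a fully substituted carbon. Simple hydrostannation of the alkyne, 5-exo closure at C10, or attack on the wrong face (if the hydrogen bond does not hold the conformation) would all defeat it. The fallback sets out from 5 and comes back at 8, skipping step 4. The alkyne of 5 is semihydrogenated (H2, Pd/CaCO3 poisoned with Pb(OAc)2, quinoline) to (S)-2-(1-hydroxypent-4-en-1-yl)-3-methylcyclohex-2-en-1-one F1. F1 is then cyclized by iron-hydride hydrogen-atom transfer (Fe(acac)3, PhSiH3, EtOH, 60 °C): the secondary C4 radical adds to C5 and the iron enolate is protonated anti to C14. This gives 8 directly, but C4 is then set in the C–C bond-forming event with little bias, so the C4 epimer 1α-hydroxy-4α,5β-dimethyl-10αH-decalin-9-one F2 is also formed and must be separated.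

Step 8 (copper-hydride reduction and oxidation). Hydride could add 1,6 to the dienone and give the isopropylidene isomer, or attack the β face; dimethyldioxirane could also touch the isopropenyl group. The target is the less stable C10 epimer (the cis-fused isomer lets the isopropenyl group sit equatorial), so no basic rescue is possible after this point. The fallback sets out from 14 and comes back at 17. Dienone 14 is reduced through its iminium ion (Hantzsch ester, benzylammonium trifluoroacetate (20 mol %), dioxane, 60 °C), again from the α face, to 1α-acetoxy-7αH,10αH-eremophil-11-en-9-one F3. F3 is deprotonated kinetically at C8 (LiN(SiMe3)2, THF, −78 °C) to the lithium 8-en-9-olate F4, which is hydroxylated with 2-(phenylsulfonyl)-3-phenyloxaziridine from the α face and quenched with NH4Cl to give 17.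

Step 2 (asymmetric chromium coupling). The C–C coupling itself is reliable, but the enantiomeric excess with a hindered 2-iodoenone may be low, and every later stereocentre is relayed from C1. The fallback sets out from 5 of insufficient enantiomeric purity and comes back at 5. The alcohol is oxidized with Dess–Martin periodinane (CH2Cl2, 0 °C) to 3-methyl-2-(pent-4-ynoyl)cyclohex-2-en-1-one F5. F5 is reduced at the exocyclic, less conjugated ketone with catecholborane and (R)-1-methyl-3,3-diphenyltetrahydro-1H,3H-pyrrolo[1,2-c][1,3,2]oxazaborole (10 mol %) in toluene at −78 °C, which returns (S)-5.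

## Further compounds

F1 | step 3 | (S)-2-(1-hydroxypent-4-en-1-yl)-3-methylcyclohex-2-en-1-one | C=CCC[C@H](O)C1=C(C)CCCC1=O
F2 | step 3 | 1α-hydroxy-4α,5β-dimethyl-10αH-decalin-9-one | C1CC(=O)[C@@H]2[C@@H](O)CC[C@@H](C)[C@@]2(C)C1
F3 | step 8 | 1α-acetoxy-7αH,10αH-eremophil-11-en-9-one | C=C(C)[C@@H]1CC(=O)[C@@H]2[C@@H](OC(C)=O)CC[C@H](C)[C@@]2(C)C1
F4 | step 8 | lithium 1α-acetoxy-7αH,10αH-eremophila-8,11-dien-9-olate | [Li+].C=C(C)[C@@H]1C=C([O-])[C@@H]2[C@@H](OC(C)=O)CC[C@H](C)[C@@]2(C)C1
F5 | step 2 | 3-methyl-2-(pent-4-ynoyl)cyclohex-2-en-1-one | C#CCCC(=O)C1=C(C)CCCC1=O
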